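The winter run shows the first step: starting material falls from 14.2% at 0.417 min to 0.3% at 1.00 min, while target stands at 15.7%, and the rest of the charge is in forms not read. The first reading gives starting material a half-life near 0.148 min, far shorter than the 5.00 min at which the winter run reads target at 49.7%, so I take that step as done and count the charge, less target, as a pool waiting for reagent.

| flask | starting material | reagent | remark | time |
|---|---|---|---|---|
| noon | 0.25 M | 0.275 M | run made earlier |  |
| spring | 0.12 M | 0.275 M | run made earlier |  |
| winter | 0.19 M | 0.275 M | run made earlier |  |
| theta | 0.25 M | 0.275 M (fed, over 6.40 min) | a stirred flask in which reagent is dosed at a steady rate over 6.40 min without added volume, worked up at 8.0 min | 8.0 min |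
| beta | 0.25 M | 0.275 M | everything together in a closed stirred flask, run for 8.0 min | 8.0 min |
| zeta | 0.25 M | 0.275 M | a single well-mixed tank run continuously and read at steady state, 80.0 min in it on average |  |
| delta | 0.25 M | 0.275 M | a single well-mixed tank run continuously and read at steady state, 8.0 min in it on average |  |

- noon (time / min: target / %, starting material / %): 0.833: 12.9, 0.7; 1.50: 19.7, 0; 2.50: 29.6, 1.1; 3.00: 33.5, 1.0; 4.00: 40.7, 0.2; 5.00: 47.1, 1.3
- spring (time / min: target / %, starting material / %): 0.833: 9.9, 2.0; 1.50: 20.8, 0.6; 2.50: 31.8, 0; 3.00: 36.2, 0; 4.00: 45.1, 0; 5.00: 54.8, 0
- winter (time / min: target / %, starting material / %): 0.417: 5.8, 14.2; 0.667: 8.4, 3.7; 1.00: 15.7, 0.3; 2.00: 26.8, 2.3; 3.00: 35.6, 0.1; 5.00: 49.7, 0.9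

(readings scatter by 1 percentage point)

- the set-up with the highest amount of target at the outlet or at the end, in percent of the starting material put in ("none" if the first two lie within 2 percentage points) (theta / beta / zeta / delta / none)
- amount of target at the outlet or at the end, in percent of the starting material put in, theta
- amount of target at the outlet or at the end, in percent of the starting material put in, beta
- amount of target at the outlet or at the end, in percent of the starting material put in, zeta
- amount of target at the outlet or at the end, in percent of the starting material put in, delta

- the stated concentrations are those of everything mixed, before any reaction; amounts are the same in each set-up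
- what was read earlier has a scatter of 1 percentage point, one standard deviation
- the feed brings no volume worth counting
- the earlier runs were made in a closed, stirred flask

Starting material is the limiting reagent, with 1.10 of reagent per charge at noon. I let target grow as a constant times pool left times reagent left, each a fraction of the charge, and call that constant the pairing rate; the noon reading at 5.00 min gives 0.156 min⁻¹. The spring run, with about half the starting material, reads 0.168 min⁻¹ once scaled to the noon charge.

Pairing rate times time spent is my contact number: 1.25 for beta and delta, 12.5 for zeta. Integrated, beta reaches 59.3%. For a tank to fall level with that, its contact number would have to be 2.88; delta lies below this, while zeta stands 4.34 times above it. My tank balance gives zeta 79.3% and delta 44.8%.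

The forecast, reckoning with a loss of the unseen form, also puts zeta first, at 88% (82% to 93%), saying “conversion is nearly complete”, with beta 56%, theta 50% and delta 49%. On zeta my figure stands 8.7 percentage points lower.

Zeta gives 79.6%, the highest and 8.4 points below the forecast, with beta 59.6%, theta 45.6% and delta 44.7%; the pairing rate of 0.156 min⁻¹ had put zeta at 79.3% and delta at 44.8%.

    reagent + intermediate B → target (k = 0.0170 L mol⁻¹ s⁻¹)
    starting material → intermediate B (k = 0.0790 s⁻¹)
    starting material ⇌ intermediate A (K = 0.410, k = 0.00420 s⁻¹)
    intermediate B ⇌ intermediate D (K = 0.550, k = 0.0380 s⁻¹)
    starting material ⇌ intermediate C (K = 1.90, k = 2.50 × 10⁻⁴ s⁻¹)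

In beta, intermediate B has a half-life of 0.30 min by turning into intermediate D, forward rate only, which is shorter than the 2.5 min by meeting reagent as charged. With an equilibrium constant of 0.55 for that turning, intermediate B holds 64.5% of the pair once the two balance.

All runs are calculated for substances that don't exist.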